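The ten-membered ring is disconnected between C7 (the ring-fusion carbon β to the lactone carbonyl) and C8 (the carbinol carbon that carries the ester), in germacrane numbering. With the C11 methyl raised to an exocyclic methylene, C8–OH, C7 and C11=C13 form the homoallylic-alcohol pattern of a carbonyl allylation. The precursor is therefore a monocyclic (5R)-butenolide, a 3-(bromomethyl)furan-2(5H)-one whose C6 side chain ends in the C8 aldehyde. Divalent chromium (CrCl2) turns the bromide into an allylchromium that attacks the aldehyde through C7. One operation closes the carbocycle, sets C7 and C8 from the single C6 stereocentre and unveils the α-methylene lactone, which is then reduced to the 11S methyl lactone and esterified.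

Key step: step 14

Remark on numbering: ring carbons are C1 to C10, lactone carbons C11 and C12, C13 on C11, C14 on C10, C15 on C4. TBS = tert-butyldimethylsilyl, TBDPS = tert-butyldiphenylsilyl, PMB = 4-methoxybenzyl, TES = triethylsilyl.

Remark on the chemistry: in step 7 the ProPhenol antipode must add the alkynylzinc to the Si face of the aldehyde of 12. This is assumed to be the (S,S)-ligand; if the sense is the opposite, the mirror-image ligand is used.

Step 1
Reactants: 1 tert-butyl(but-3-yn-1-yloxy)dimethylsilane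
Product: 4 (3E)-6-(TBS-oxy)-4-methylhex-3-en-1-ol, via alkenyldimethylalane 2 (not isolated), via lithium alkenylalanate 3 (not isolated)
Conditions: Me3Al, Cp2ZrCl2 (20 mol%), CH2Cl2, 0 °C to rt; n-BuLi, THF, −78 °C; ethylene oxide, −78 °C to rt; aq. potassium sodium tartrate
Reagents that add atoms: trimethylaluminium C[Al](C)C; ethylene oxide C1CO1
Why: Negishi zirconium-catalysed syn-carboalumination adds methyl and aluminium cis across the terminal alkyne, which fixes the E geometry of the C1=C10 olefin, and the derived lithium alanate opens ethylene oxide with retention of that geometry.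

Step 2
Reactants: 4 (3E)-6-(TBS-oxy)-4-methylhex-3-en-1-ol
Product: 5 [(3E)-6-bromo-3-methylhex-3-en-1-yl]oxy(tert-butyl)dimethylsilane
Conditions: CBr4, PPh3, CH2Cl2, 0 °C
Reagents that add atoms: tetrabromomethane BrC(Br)(Br)Br
Why: Appel bromination converts the primary alcohol into the bromide under neutral conditions that leave the silyl ether and the trisubstituted olefin untouched.

Step 3
Reactants: 6 methyl 4-hydroxybut-2-ynoate
Product: 7 methyl 4-(TBDPS-oxy)but-2-ynoate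
Conditions: TBDPSCl, imidazole, CH2Cl2, 0 °C to rt
Reagents that add atoms: tert-butyl(chloro)diphenylsilane CC(C)(C)[Si](Cl)(c1ccccc1)c1ccccc1
Why: Standard silylation of the primary propargylic alcohol gives a robust ether that should survive every later step up to the final deprotection.

Step 4
Reactants: 5 [(3E)-6-bromo-3-methylhex-3-en-1-yl]oxy(tert-butyl)dimethylsilane; 7 methyl 4-(TBDPS-oxy)but-2-ynoate
Product: 10 methyl (2Z,6E)-9-(TBS-oxy)-3-[(TBDPS-oxy)methyl]-7-methylnona-2,6-dienoate, via alkylmagnesium bromide 8 (not isolated), via alkylcopper 9 (not isolated)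
Conditions: Mg, THF, rt; CuBr·SMe2 (1 equiv), THF, −78 to −40 °C; then 7, −78 °C; MeOH then aq. NH4Cl at −78 °C
Reagents that add atoms: none
Why: Syn-carbocupration (conjugate addition) of the organocopper to the ynoate at −78 °C and protonation of the alkenylcopper with retention place the new chain trans to the ester, so that C15 and C6 end up cis on the C4=C5 olefin.

Step 5
Reactants: 10 methyl (2Z,6E)-9-(TBS-oxy)-3-[(TBDPS-oxy)methyl]-7-methylnona-2,6-dienoate
Product: 11 (2Z,6E)-9-(TBS-oxy)-3-[(TBDPS-oxy)methyl]-7-methylnona-2,6-dien-1-ol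
Conditions: i-Bu2AlH (2.2 equiv), CH2Cl2, −78 °C; aq. potassium sodium tartrate
Reagents that add atoms: none
Why: i-Bu2AlH reduces the conjugated ester by 1,2-addition to the allylic alcohol without touching the olefin geometry.

Step 6
Reactants: 11 (2Z,6E)-9-(TBS-oxy)-3-[(TBDPS-oxy)methyl]-7-methylnona-2,6-dien-1-ol
Product: 12 (2Z,6E)-9-(TBS-oxy)-3-[(TBDPS-oxy)methyl]-7-methylnona-2,6-dienal
Conditions: MnO2 (excess), CH2Cl2, rt
Reagents that add atoms: none
Why: MnO2 oxidises the allylic alcohol selectively to the enal under neutral conditions that should not isomerise the Z olefin.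

Step 7
Reactants: 12 (2Z,6E)-9-(TBS-oxy)-3-[(TBDPS-oxy)methyl]-7-methylnona-2,6-dienal; 13 1-methoxy-4-[(prop-2-yn-1-yloxy)methyl]benzene
Product: 15 (4R,5Z,9E)-12-(TBS-oxy)-6-[(TBDPS-oxy)methyl]-1-(PMB-oxy)-10-methyldodeca-5,9-dien-2-yn-4-ol, via alkynyl(methyl)zinc 14 (not isolated)
Conditions: (S,S)-ProPhenol (20 mol%), Me2Zn (3 equiv), Ph3PO (40 mol%), toluene, 0 °C
Reagents that add atoms: none
Why: ProPhenol dinuclear zinc alkynylation adds the alkynylzinc to the Si face of the enal within the chiral pocket of the catalyst, which sets C6 as R.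

Step 8
Reactants: 15 (4R,5Z,9E)-12-(TBS-oxy)-6-[(TBDPS-oxy)methyl]-1-(PMB-oxy)-10-methyldodeca-5,9-dien-2-yn-4-ol
Product: 17 (2Z,4R,5Z,9E)-12-(TBS-oxy)-6-[(TBDPS-oxy)methyl]-2-iodo-1-(PMB-oxy)-10-methyldodeca-2,5,9-trien-4-ol, via cyclic sodium alkenylalanate 16 (not isolated)
Conditions: NaAlH2(OCH2CH2OMe)2, THF, 0 °C; EtOAc; then iodine, THF, −78 to 0 °C
Reagents that add atoms: iodine [I][I]
Why: Hydroxyl-directed trans-hydroalumination of the propargylic alcohol delivers hydride to C7 and aluminium to C11, and iodinolysis of the carbon–aluminium bond with retention gives the Z-iodoalkene with iodine cis to the carbinol carbon.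

Step 9
Reactants: 17 (2Z,4R,5Z,9E)-12-(TBS-oxy)-6-[(TBDPS-oxy)methyl]-2-iodo-1-(PMB-oxy)-10-methyldodeca-2,5,9-trien-4-ol
Product: 18 (5R)-5-[(1Z,5E)-8-(TBS-oxy)-2-[(TBDPS-oxy)methyl]-6-methylocta-1,5-dien-1-yl]-3-[(PMB-oxy)methyl]furan-2(5H)-one
Conditions: Pd(PPh3)4 (5 mol%), CO (1 atm), K2CO3, THF, rt
Reagents that add atoms: carbon monoxide [C-]#[O+]
Why: Carbonylative lactonisation proceeds by oxidative addition of zerovalent palladium to the carbon–iodine bond, CO insertion and capture of the acylpalladium by the cis-disposed C6 hydroxyl, which closes the butenolide without involving the stereocentre.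

Step 10
Reactants: 18 (5R)-5-[(1Z,5E)-8-(TBS-oxy)-2-[(TBDPS-oxy)methyl]-6-methylocta-1,5-dien-1-yl]-3-[(PMB-oxy)methyl]furan-2(5H)-one
Product: 19 (5R)-5-[(1Z,5E)-8-(TBS-oxy)-2-[(TBDPS-oxy)methyl]-6-methylocta-1,5-dien-1-yl]-3-(hydroxymethyl)furan-2(5H)-one
Conditions: DDQ, CH2Cl2/pH 7 buffer, 0 °C
Reagents that add atoms: none
Why: Oxidative cleavage of the electron-rich PMB ether by DDQ frees the C13 hydroxyl while both silyl ethers stay in place.

Step 11
Reactants: 19 (5R)-5-[(1Z,5E)-8-(TBS-oxy)-2-[(TBDPS-oxy)methyl]-6-methylocta-1,5-dien-1-yl]-3-(hydroxymethyl)furan-2(5H)-one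
Product: 20 (5R)-3-(bromomethyl)-5-[(1Z,5E)-8-(TBS-oxy)-2-[(TBDPS-oxy)methyl]-6-methylocta-1,5-dien-1-yl]furan-2(5H)-one
Conditions: CBr4, PPh3, CH2Cl2, 0 °C
Reagents that add atoms: tetrabromomethane BrC(Br)(Br)Br
Why: Appel bromination of the primary allylic alcohol gives the allylic bromide under neutral conditions that spare the base-sensitive C6–H.

Step 12
Reactants: 20 (5R)-3-(bromomethyl)-5-[(1Z,5E)-8-(TBS-oxy)-2-[(TBDPS-oxy)methyl]-6-methylocta-1,5-dien-1-yl]furan-2(5H)-one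
Product: 21 (5R)-3-(bromomethyl)-5-[(1Z,5E)-2-[(TBDPS-oxy)methyl]-8-hydroxy-6-methylocta-1,5-dien-1-yl]furan-2(5H)-one
Conditions: 48% aq. HF, MeCN, 0 °C
Reagents that add atoms: none
Why: Acidic fluoride removes the primary TBS ether much faster than the TBDPS ether and should not displace the allylic bromide.

Step 13
Reactants: 21 (5R)-3-(bromomethyl)-5-[(1Z,5E)-2-[(TBDPS-oxy)methyl]-8-hydroxy-6-methylocta-1,5-dien-1-yl]furan-2(5H)-one
Product: 22 (3E,7Z)-8-[(2R)-4-(bromomethyl)-5-oxo-2,5-dihydrofuran-2-yl]-7-[(TBDPS-oxy)methyl]-3-methylocta-3,7-dienal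
Conditions: Dess–Martin periodinane, NaHCO3, CH2Cl2, 0 °C; crude aldehyde used at once
Reagents that add atoms: none
Why: Buffered Dess–Martin oxidation gives the β,γ-unsaturated aldehyde under mild non-basic conditions that should avoid migration of the C1=C10 olefin into conjugation.

Step 14
Reactants: 22 (3E,7Z)-8-[(2R)-4-(bromomethyl)-5-oxo-2,5-dihydrofuran-2-yl]-7-[(TBDPS-oxy)methyl]-3-methylocta-3,7-dienal
Product: 24 (3aR,4S,6E,10Z,11aR)-10-[(TBDPS-oxy)methyl]-4-hydroxy-6-methyl-3-methylidene-3a,4,5,8,9,11a-hexahydrocyclodeca[b]furan-2(3H)-one, via allylchromium dichloride 23 (not isolated)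
Conditions: CrCl2 (8 equiv), THF, rt, 22 added by syringe pump over 12 h (final 0.002 M); aq. NH4Cl
Reagents that add atoms: none
Why: Two equivalents of divalent chromium reduce the allylic C13–Br bond to allylchromium 23, which adds to the tethered aldehyde through its γ-carbon C7 in a six-membered chair (Zimmerman–Traxler) transition state with allylic transposition, leaving C11=C13 as the exocyclic methylene. The closest known reaction type is the intramolecular Nozaki–Hiyama–Kishi allylation that closes ten- to fourteen-membered carbocycles from 2-(bromomethyl)acrylate-type bromides, bromomethylbutenolides included. The ten-membered ring closes by 1,2-addition of C7 to the C8 carbonyl (a 10-exo-trig closure onto C=O), and the lactone ring is already in place. C7 is set by the C6 stereocentre, because the aldehyde arm reaches the butenolide face opposite to the C5 side chain and the ring fusion becomes trans; C8 is set by the chair, in which the ring-locked allylchromium (C6 trans to CH2Cr) and an equatorial C9 give the 7,8-anti (4S) carbinol. The step needs γ- over α-attack, which is intrinsic to allylchromium reagents, and ring closure over oligomerisation, which slow addition at high dilution and the two trisubstituted olefins, both trans within the forming ring, should secure. The neutral medium should leave the β,γ-unsaturated aldehyde, the epimerisable C6–H and the silyl ether untouched.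

Step 15
Reactants: 24 (3aR,4S,6E,10Z,11aR)-10-[(TBDPS-oxy)methyl]-4-hydroxy-6-methyl-3-methylidene-3a,4,5,8,9,11a-hexahydrocyclodeca[b]furan-2(3H)-one
Product: 25 (3S,3aR,4S,6E,10Z,11aR)-10-[(TBDPS-oxy)methyl]-4-hydroxy-3,6-dimethyl-3a,4,5,8,9,11a-hexahydrocyclodeca[b]furan-2(3H)-one
Conditions: NaBH4, MeOH, 0 °C
Reagents that add atoms: none
Why: Conjugate hydride addition to the α-methylene lactone gives an enolate whose protonation under the equilibrating methanolic conditions places the new C11 methyl trans to the C7–C8 bond (11S), the outcome usual for borohydride reduction of trans-fused germacranolides.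

Step 16
Reactants: 26 ethyl 2-(hydroxymethyl)prop-2-enoate
Product: 27 ethyl 2-[(TBS-oxy)methyl]prop-2-enoate
Conditions: TBSCl, imidazole, CH2Cl2, 0 °C to rt
Reagents that add atoms: tert-butyl(chloro)dimethylsilane CC(C)(C)[Si](C)(C)Cl
Why: Silylation of the primary allylic alcohol protects the hydroxymethyl group of the acrylate for the coupling.

Step 17
Reactants: 27 ethyl 2-[(TBS-oxy)methyl]prop-2-enoate
Product: 28 2-[(TBS-oxy)methyl]prop-2-enoic acid
Conditions: LiOH, THF/H2O, 0 °C; then 1 M HCl to pH 3 at 0 °C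
Reagents that add atoms: lithium hydroxide [Li+].[OH-]
Why: Saponification of the ethyl ester at low temperature gives the acid while the silyl ether should survive.

Step 18
Reactants: 25 (3S,3aR,4S,6E,10Z,11aR)-10-[(TBDPS-oxy)methyl]-4-hydroxy-3,6-dimethyl-3a,4,5,8,9,11a-hexahydrocyclodeca[b]furan-2(3H)-one; 28 2-[(TBS-oxy)methyl]prop-2-enoic acid
Product: 29 (3S,3aR,4S,6E,10Z,11aR)-10-[(TBDPS-oxy)methyl]-3,6-dimethyl-2-oxo-2,3,3a,4,5,8,9,11a-octahydrocyclodeca[b]furan-4-yl 2-[(TBS-oxy)methyl]prop-2-enoate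
Conditions: EDC·HCl, DMAP, CH2Cl2, 0 °C to rt
Reagents that add atoms: none
Why: Carbodiimide-mediated Steglich esterification acylates the only free hydroxyl, the secondary C8 alcohol, with retention of configuration.

Step 19
Reactants: 29 (3S,3aR,4S,6E,10Z,11aR)-10-[(TBDPS-oxy)methyl]-3,6-dimethyl-2-oxo-2,3,3a,4,5,8,9,11a-octahydrocyclodeca[b]furan-4-yl 2-[(TBS-oxy)methyl]prop-2-enoate
Product: 30 (3S,3aR,4S,6E,10Z,11aR)-10-(hydroxymethyl)-3,6-dimethyl-2-oxo-2,3,3a,4,5,8,9,11a-octahydrocyclodeca[b]furan-4-yl 2-(hydroxymethyl)prop-2-enoate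
Conditions: HF·pyridine, pyridine, THF, 0 °C to rt
Reagents that add atoms: none
Why: Buffered HF·pyridine cleaves both silyl ethers without base, which should avoid acyl migration and conjugate addition to the acrylate.

Compound list

1 | tert-butyl(but-3-yn-1-yloxy)dimethylsilane | C#CCCO[Si](C)(C)C(C)(C)C | starting material
2 | [(1E)-4-(TBS-oxy)-2-methylbut-1-en-1-yl]dimethylalane | C[Al](C)/C=C(C)/CCO[Si](C)(C)C(C)(C)C | intermediate
3 | lithium butyl[(1E)-4-(TBS-oxy)-2-methylbut-1-en-1-yl]dimethylalanate | [Li+].CCCC[Al-](C)(C)/C=C(C)/CCO[Si](C)(C)C(C)(C)C | intermediate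
4 | (3E)-6-(TBS-oxy)-4-methylhex-3-en-1-ol | OCC/C=C(C)/CCO[Si](C)(C)C(C)(C)C | intermediate
5 | [(3E)-6-bromo-3-methylhex-3-en-1-yl]oxy(tert-butyl)dimethylsilane | BrCC/C=C(C)/CCO[Si](C)(C)C(C)(C)C | intermediate
6 | methyl 4-hydroxybut-2-ynoate | COC(=O)C#CCO | starting material
7 | methyl 4-(TBDPS-oxy)but-2-ynoate | COC(=O)C#CCO[Si](c1ccccc1)(c1ccccc1)C(C)(C)C | intermediate
8 | [(3E)-6-(TBS-oxy)-4-methylhex-3-en-1-yl]magnesium bromide | Br[Mg]CC/C=C(C)/CCO[Si](C)(C)C(C)(C)C | intermediate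
9 | [(3E)-6-(TBS-oxy)-4-methylhex-3-en-1-yl]copper (monovalent copper, as its MgBr2 complex) | [Cu]CC/C=C(C)/CCO[Si](C)(C)C(C)(C)C | intermediate
10 | methyl (2Z,6E)-9-(TBS-oxy)-3-[(TBDPS-oxy)methyl]-7-methylnona-2,6-dienoate | COC(=O)/C=C(CO[Si](c1ccccc1)(c1ccccc1)C(C)(C)C)/CC/C=C(C)/CCO[Si](C)(C)C(C)(C)C | intermediate
11 | (2Z,6E)-9-(TBS-oxy)-3-[(TBDPS-oxy)methyl]-7-methylnona-2,6-dien-1-ol | OC/C=C(CO[Si](c1ccccc1)(c1ccccc1)C(C)(C)C)/CC/C=C(C)/CCO[Si](C)(C)C(C)(C)C | intermediate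
12 | (2Z,6E)-9-(TBS-oxy)-3-[(TBDPS-oxy)methyl]-7-methylnona-2,6-dienal | O=C/C=C(CO[Si](c1ccccc1)(c1ccccc1)C(C)(C)C)/CC/C=C(C)/CCO[Si](C)(C)C(C)(C)C | intermediate
13 | 1-methoxy-4-[(prop-2-yn-1-yloxy)methyl]benzene (PMB propargyl ether) | C#CCOCc1ccc(OC)cc1 | starting material
14 | methyl[3-(PMB-oxy)prop-1-yn-1-yl]zinc | C[Zn]C#CCOCc1ccc(OC)cc1 | intermediate
15 | (4R,5Z,9E)-12-(TBS-oxy)-6-[(TBDPS-oxy)methyl]-1-(PMB-oxy)-10-methyldodeca-5,9-dien-2-yn-4-ol | CC(C)(C)[Si](C)(C)OCC/C(C)=C/CC/C(CO[Si](c1ccccc1)(c1ccccc1)C(C)(C)C)=C/[C@@H](O)C#CCOCc1ccc(OC)cc1 | intermediate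
16 | sodium (5R)-2,2-bis(2-methoxyethoxy)-3-[(PMB-oxy)methyl]-5-[(1Z,5E)-8-(TBS-oxy)-2-[(TBDPS-oxy)methyl]-6-methylocta-1,5-dien-1-yl]-2,5-dihydro-1,2-oxaluminol-2-uide | [Na+].COCCO[Al-]1(OCCOC)O[C@@H](C=C1COCc1ccc(OC)cc1)/C=C(CO[Si](c1ccccc1)(c1ccccc1)C(C)(C)C)/CC/C=C(C)/CCO[Si](C)(C)C(C)(C)C | intermediate
17 | (2Z,4R,5Z,9E)-12-(TBS-oxy)-6-[(TBDPS-oxy)methyl]-2-iodo-1-(PMB-oxy)-10-methyldodeca-2,5,9-trien-4-ol | CC(C)(C)[Si](C)(C)OCC/C(C)=C/CC/C(CO[Si](c1ccccc1)(c1ccccc1)C(C)(C)C)=C/[C@@H](O)/C=C(I)/COCc1ccc(OC)cc1 | intermediate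
18 | (5R)-5-[(1Z,5E)-8-(TBS-oxy)-2-[(TBDPS-oxy)methyl]-6-methylocta-1,5-dien-1-yl]-3-[(PMB-oxy)methyl]furan-2(5H)-one | CC(C)(C)[Si](C)(C)OCC/C(C)=C/CC/C(CO[Si](c1ccccc1)(c1ccccc1)C(C)(C)C)=C/[C@H]1OC(=O)C(COCc2ccc(OC)cc2)=C1 | intermediate
19 | (5R)-5-[(1Z,5E)-8-(TBS-oxy)-2-[(TBDPS-oxy)methyl]-6-methylocta-1,5-dien-1-yl]-3-(hydroxymethyl)furan-2(5H)-one | CC(C)(C)[Si](C)(C)OCC/C(C)=C/CC/C(CO[Si](c1ccccc1)(c1ccccc1)C(C)(C)C)=C/[C@H]1OC(=O)C(CO)=C1 | intermediate
20 | (5R)-3-(bromomethyl)-5-[(1Z,5E)-8-(TBS-oxy)-2-[(TBDPS-oxy)methyl]-6-methylocta-1,5-dien-1-yl]furan-2(5H)-one | CC(C)(C)[Si](C)(C)OCC/C(C)=C/CC/C(CO[Si](c1ccccc1)(c1ccccc1)C(C)(C)C)=C/[C@H]1OC(=O)C(CBr)=C1 | intermediate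
21 | (5R)-3-(bromomethyl)-5-[(1Z,5E)-2-[(TBDPS-oxy)methyl]-8-hydroxy-6-methylocta-1,5-dien-1-yl]furan-2(5H)-one | OCC/C(C)=C/CC/C(CO[Si](c1ccccc1)(c1ccccc1)C(C)(C)C)=C/[C@H]1OC(=O)C(CBr)=C1 | intermediate
22 | (3E,7Z)-8-[(2R)-4-(bromomethyl)-5-oxo-2,5-dihydrofuran-2-yl]-7-[(TBDPS-oxy)methyl]-3-methylocta-3,7-dienal | O=CC/C(C)=C/CC/C(CO[Si](c1ccccc1)(c1ccccc1)C(C)(C)C)=C/[C@H]1OC(=O)C(CBr)=C1 | intermediate
23 | allylchromium dichloride from 22 (trivalent chromium on C13) | O=CC/C(C)=C/CC/C(CO[Si](c1ccccc1)(c1ccccc1)C(C)(C)C)=C/[C@H]1OC(=O)C(C[Cr](Cl)Cl)=C1 | intermediate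
24 | (3aR,4S,6E,10Z,11aR)-10-[(TBDPS-oxy)methyl]-4-hydroxy-6-methyl-3-methylidene-3a,4,5,8,9,11a-hexahydrocyclodeca[b]furan-2(3H)-one | O[C@H]1C/C(C)=C/CC/C(CO[Si](c3ccccc3)(c3ccccc3)C(C)(C)C)=C/[C@H]2OC(=O)C(=C)[C@H]12 | intermediate
25 | (3S,3aR,4S,6E,10Z,11aR)-10-[(TBDPS-oxy)methyl]-4-hydroxy-3,6-dimethyl-3a,4,5,8,9,11a-hexahydrocyclodeca[b]furan-2(3H)-one | O[C@H]1C/C(C)=C/CC/C(CO[Si](c3ccccc3)(c3ccccc3)C(C)(C)C)=C/[C@H]2OC(=O)[C@@H](C)[C@H]12 | intermediate
26 | ethyl 2-(hydroxymethyl)prop-2-enoate | C=C(CO)C(=O)OCC | starting material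
27 | ethyl 2-[(TBS-oxy)methyl]prop-2-enoate | C=C(CO[Si](C)(C)C(C)(C)C)C(=O)OCC | intermediate
28 | 2-[(TBS-oxy)methyl]prop-2-enoic acid | C=C(CO[Si](C)(C)C(C)(C)C)C(=O)O | intermediate
29 | (3S,3aR,4S,6E,10Z,11aR)-10-[(TBDPS-oxy)methyl]-3,6-dimethyl-2-oxo-2,3,3a,4,5,8,9,11a-octahydrocyclodeca[b]furan-4-yl 2-[(TBS-oxy)methyl]prop-2-enoate | C=C(CO[Si](C)(C)C(C)(C)C)C(=O)O[C@H]1C/C(C)=C/CC/C(CO[Si](c3ccccc3)(c3ccccc3)C(C)(C)C)=C/[C@H]2OC(=O)[C@@H](C)[C@H]12 | intermediate
30 | (3S,3aR,4S,6E,10Z,11aR)-10-(hydroxymethyl)-3,6-dimethyl-2-oxo-2,3,3a,4,5,8,9,11a-octahydrocyclodeca[b]furan-4-yl 2-(hydroxymethyl)prop-2-enoate | C=C(CO)C(=O)O[C@H]1C/C(C)=C/CC/C(CO)=C/[C@H]2OC(=O)[C@@H](C)[C@H]12 | target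

Total step count: 19. Longest linear sequence: 16 steps (steps 1, 2, 4 to 15, 18, 19).

Steps most likely to fail

Step 14. The aldehyde carbonyl may be attacked on its other face in the macrocyclic transition state, so that the C8 carbinol forms with the wrong configuration or as a mixture. The fallback sets out from aldehyde 22 and comes back at ester 29. The cyclisation is run as in step 14 and the (3aR,4R,6E,10Z,11aR)-epimer of the carbinol F1 is separated. It is reduced with NaBH4 in MeOH at 0 °C as in step 15 to the (3S,3aR,4R,6E,10Z,11aR)-dihydro alcohol F2. F2 is then esterified with acid 28 under Mitsunobu conditions (PPh3, DIAD, toluene, 0 °C), which inverts C8 and should give 29 directly, so both C8 epimers converge on the same ester.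

Step 15. The enolate may be protonated on the wrong face at C11, and the lactone acyl group may migrate to the free C8 hydroxyl under the basic methanolic conditions. The fallback sets out from 24 and comes back at 25. Silylation (TESOTf, 2,6-lutidine, CH2Cl2, −78 °C) gives the C8 triethylsilyl ether F3. Hydrogenation of the exocyclic methylene with H2 (1 atm) and RhCl(PPh3)3 in benzene, which leaves trisubstituted olefins alone, should give the dihydro lactone as its (3R)-epimer F4 and its (3S)-epimer F5. DBU in toluene at 60 °C then equilibrates the mixture to F5, with the methyl trans to the C7–C8 bond and no free hydroxyl to accept the acyl group. Buffered HF·pyridine in THF at 0 °C removes the triethylsilyl group selectively and gives 25.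

Step 9. Zerovalent palladium may ionise the newly formed allylic lactone C6–O bond, and the carbonate base may epimerise the doubly activated C6–H. The fallback sets out from iodide 17 and comes back at butenolide 18 without palladium. MeLi (1 equiv) and then t-BuLi (2 equiv) in Et2O at −78 °C give the lithium alkoxide alkenyllithium F6 by iodine–lithium exchange with retention. Quenching with CO2 and acidification to pH 3 give the Z-configured hydroxy acid F7, which should close to 18 on standing or with catalytic pyridinium p-toluenesulfonate.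

Further compounds

F1 | step 14 | (3aR,4R,6E,10Z,11aR)-10-[(TBDPS-oxy)methyl]-4-hydroxy-6-methyl-3-methylidene-3a,4,5,8,9,11a-hexahydrocyclodeca[b]furan-2(3H)-one | O[C@@H]1C/C(C)=C/CC/C(CO[Si](c3ccccc3)(c3ccccc3)C(C)(C)C)=C/[C@H]2OC(=O)C(=C)[C@H]12
F2 | step 14 | (3S,3aR,4R,6E,10Z,11aR)-10-[(TBDPS-oxy)methyl]-4-hydroxy-3,6-dimethyl-3a,4,5,8,9,11a-hexahydrocyclodeca[b]furan-2(3H)-one | O[C@@H]1C/C(C)=C/CC/C(CO[Si](c3ccccc3)(c3ccccc3)C(C)(C)C)=C/[C@H]2OC(=O)[C@@H](C)[C@H]12
F3 | step 15 | (3aS,4S,6E,10Z,11aR)-10-[(TBDPS-oxy)methyl]-6-methyl-3-methylidene-4-(triethylsilyloxy)-3a,4,5,8,9,11a-hexahydrocyclodeca[b]furan-2(3H)-one | CC[Si](CC)(CC)O[C@H]1C/C(C)=C/CC/C(CO[Si](c3ccccc3)(c3ccccc3)C(C)(C)C)=C/[C@H]2OC(=O)C(=C)[C@H]12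
F4 | step 15 | (3R,3aS,4S,6E,10Z,11aR)-10-[(TBDPS-oxy)methyl]-3,6-dimethyl-4-(triethylsilyloxy)-3a,4,5,8,9,11a-hexahydrocyclodeca[b]furan-2(3H)-one | CC[Si](CC)(CC)O[C@H]1C/C(C)=C/CC/C(CO[Si](c3ccccc3)(c3ccccc3)C(C)(C)C)=C/[C@H]2OC(=O)[C@H](C)[C@H]12
F5 | step 15 | (3S,3aS,4S,6E,10Z,11aR)-10-[(TBDPS-oxy)methyl]-3,6-dimethyl-4-(triethylsilyloxy)-3a,4,5,8,9,11a-hexahydrocyclodeca[b]furan-2(3H)-one | CC[Si](CC)(CC)O[C@H]1C/C(C)=C/CC/C(CO[Si](c3ccccc3)(c3ccccc3)C(C)(C)C)=C/[C@H]2OC(=O)[C@@H](C)[C@H]12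
F6 | step 9 | dilithio derivative of 17 (lithium alkoxide at C6 and alkenyllithium at C11) | CC(C)(C)[Si](C)(C)OCC/C(C)=C/CC/C(CO[Si](c1ccccc1)(c1ccccc1)C(C)(C)C)=C/[C@@H](O[Li])/C=C([Li])/COCc1ccc(OC)cc1
F7 | step 9 | (2Z,4R,5Z,9E)-12-(TBS-oxy)-6-[(TBDPS-oxy)methyl]-4-hydroxy-2-[(PMB-oxy)methyl]-10-methyldodeca-2,5,9-trienoic acid | CC(C)(C)[Si](C)(C)OCC/C(C)=C/CC/C(CO[Si](c1ccccc1)(c1ccccc1)C(C)(C)C)=C/[C@@H](O)/C=C(C(=O)O)/COCc1ccc(OC)cc1
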